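**Plan**

1. Numbering of the fused bicycle: O(1)–O(2)–C(3)–C(4)–C(4a)–O(5)–C(6)–C(7)–C(7a). The retrosynthesis first opens the peroxyhemiketal bond O(1)–C(7a) (ring–chain tautomer 24). It then cuts C(4)–C(4a) and O(2)–C(3) together, giving a masked 5-methyltetronic acid (20), the side-chain diene 16 and O2. Diene 16 is cut at the benzylic C–C bond, the alkyne and the isopropenyl group back to (R)-citronellal.
2. Enabling feature: the dioxane is a 1,2-dioxan-3-ol whose hemiketal carbon C(7a) is the ketone of a β-keto-γ-lactone. C(4a) is the oxygen-bearing α′ carbon of that ketone, and C(3) is a fully substituted peroxide carbon 1,3 to it. This is the array that an α′-keto radical, a CH2=C(Me)R alkene and O2 assemble.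
3. Forward order: chain 16 from citronellal (steps 1–7); furanone 20, which carries the five-membered ring from then on (steps 8–9); aerobic radical union (step 10); unmasking of the ketone and closure of the dioxane ring (step 11).
4. Stereochemistry: the side-chain centre comes from (R)-citronellal, and C(7a) follows C(4a) through the cis ring fusion. C(4a) and C(3) are formed without control in step 10, so the target is separated from three diastereomers at the end. The fallback for step 10 puts C(4a) under catalyst control.

Key step: step 10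

Remark: the target is assumed, like other cyclic peroxyhemiketals, to be more stable than its open hydroperoxy tetronic acid tautomer 24, so that 24 closes spontaneously.

**Route**

Step 1
Reactants: 1 (R)-citronellal; 2 methylmagnesium bromide
Product: 3 (4R)-4,8-dimethylnon-7-en-2-ol (both C2 epimers)
Conditions: MeMgBr, Et2O, 0 °C; aq. NH4Cl
Reagents that add atoms: methylmagnesium bromide, C[Mg]Br
Why: Grignard addition to the aldehyde should be clean; the new carbinol centre is removed by oxidation in step 5 and the citronellal centre is not touched.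

Step 2
Reactants: 3 (4R)-4,8-dimethylnon-7-en-2-ol; 4 ozone
Product: 5 (4R)-4-methylheptane-1,6-diol (both C6 epimers)
Conditions: O3, CH2Cl2/MeOH, −78 °C; then NaBH4, −78 → 0 °C
Reagents that add atoms: ozone, [O-][O+]=O
Why: Ozonolysis with reductive work-up should cut the trisubstituted alkene to the primary alcohol while no other alkene is yet present.

Step 3
Reactants: 5 (4R)-4-methylheptane-1,6-diol; 6 4-methylbenzenesulfonyl chloride
Product: 7 (4R)-6-hydroxy-4-methylheptyl 4-methylbenzenesulfonate
Conditions: TsCl (1.05 equiv), pyridine, CH2Cl2, −10 °C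
Reagents that add atoms: 4-methylbenzenesulfonyl chloride, Cc1ccc(cc1)S(=O)(=O)Cl
Why: Sulfonylation should select the unhindered primary hydroxyl over the secondary one on steric grounds.

Step 4
Reactants: 7 (4R)-6-hydroxy-4-methylheptyl 4-methylbenzenesulfonate; 8 lithium acetylide ethylenediamine complex
Product: 9 (4R)-4-methylnon-8-yn-2-ol
Conditions: LiC≡CH·H2NCH2CH2NH2 (3 equiv), DMSO, 23 °C
Reagents that add atoms: lithium acetylide ethylenediamine complex, [Li]C#C.NCCN
Why: Acetylide alkylation (SN2 at the primary tosylate) should give the terminal alkyne; the secondary alkoxide only consumes one equivalent of base.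

Step 5
Reactants: 9 (4R)-4-methylnon-8-yn-2-ol
Product: 10 (4R)-4-methylnon-8-yn-2-one
Conditions: Dess–Martin periodinane, NaHCO3, CH2Cl2, 23 °C
Reagents that add atoms: none
Why: Dess–Martin oxidation should give the methyl ketone; the stereocentre is β to the carbonyl and cannot epimerise.

Step 6
Reactants: 10 (4R)-4-methylnon-8-yn-2-one; 11 methyltriphenylphosphonium bromide
Product: 12 (4R)-2,4-dimethylnon-1-en-8-yne
Conditions: Ph3PCH3Br, KOtBu, THF, 0 → 23 °C
Reagents that add atoms: methyltriphenylphosphonium bromide, C[P+](c1ccccc1)(c1ccccc1)c1ccccc1.[Br-]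
Why: Wittig methylenation of the methyl ketone should install the 1,1-disubstituted alkene; the ylide is not basic enough to deprotonate the terminal alkyne.

Step 7
Reactants: 12 (4R)-2,4-dimethylnon-1-en-8-yne; 13 trimethylaluminium; 14 benzyl bromide
Product: 16 (4R,8E)-2,4,8-trimethyl-10-phenyldeca-1,8-diene, via alkenyldimethylalane 15 (not isolated)
Conditions: Me3Al (2 equiv), Cp2ZrCl2 (0.25 equiv), CH2Cl2, 23 °C; then BnBr, Pd(PPh3)4 (5 mol%), THF, 23 °C
Reagents that add atoms: trimethylaluminium, C[Al](C)C; benzyl bromide, BrCc1ccccc1
Why: Negishi zirconium-catalysed carboalumination adds Me and Al syn across the alkyne (Me to the inner carbon; the 1,1-disubstituted alkene is inert), and cross-coupling of the alane with benzyl bromide on zerovalent palladium proceeds with retention, fixing the E geometry.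

Step 8
Reactants: 17 methyl 3-oxopentanoate; 18 bromine
Product: 19 methyl 4-bromo-3-oxopentanoate (racemic)
Conditions: Br2 (1.0 equiv), CHCl3, 0 → 23 °C
Reagents that add atoms: bromine, BrBr
Why: Bromination of the β-keto ester under HBr-equilibrating conditions should end at the 4-bromo isomer, the usual entry to 4-halo-3-oxo esters.

Step 9
Reactants: 19 methyl 4-bromo-3-oxopentanoate
Product: 20 5-methoxy-2-methylfuran-3(2H)-one (racemic)
Conditions: Et3N (1.1 equiv), Et2O, 0 → 23 °C
Reagents that add atoms: none
Why: The ester enolate should close by 5-exo-tet O-alkylation through the ester carbonyl oxygen (C-alkylation would need a three-membered ring), the known route from 4-halo-3-oxo esters to 5-alkoxyfuran-3(2H)-ones.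

Step 10
Reactants: 16 (4R,8E)-2,4,8-trimethyl-10-phenyldeca-1,8-diene; 20 5-methoxy-2-methylfuran-3(2H)-one; 21 dioxygen
Product: 22 (2R)-2-[(2R,4R,8E)-2-hydroperoxy-2,4,8-trimethyl-10-phenyldec-8-en-1-yl]-5-methoxy-2-methylfuran-3(2H)-one (formed together with its three diastereomers at furanone C2 and side-chain C2)
Conditions: anhydrous Mn(OAc)3 (0.2 equiv), NaOAc, glacial AcOH, 4 Å MS, dry air (1 atm), 23 °C, dark; 20 in three-fold excess
Reagents that add atoms: dioxygen, O=O
Why: Proposed new method: Mn(OAc)3 should form the trivalent-manganese enolate of 20 at C2, its only enolisable position (the enol is an aromatic 3-hydroxyfuran), and inner-sphere electron transfer gives a furanyloxyl-type radical with carbon spin density at C2 only, which adds to the CH2 terminus of the 1,1-disubstituted alkene of 16 (the C(4)–C(4a) bond); the tertiary radical so formed captures dioxygen (the O(2)–C(3) bond) and the peroxyl radical is reduced by Mn(OAc)2 to hydroperoxide 22 with return of the trivalent oxidant. The closest known reaction type is the Mn(OAc)3/O2 three-component [2+2+2] peroxidation of 1,3-dicarbonyl compounds, tetronic acids included, with alkenes to 1,2-dioxan-3-ols, together with the Mn(OAc)3 α′-oxidation of β-alkoxy enones; the transposed enol ether in 20 is needed because free 5-methyltetronic acid would be oxidised between its two carbonyl groups and give the wrongly fused peroxide. The step closes no ring itself: the vinylogous carbonate carbonyl of 22 is too deactivated to be attacked, and the 1,2-dioxane closes in step 11 by 6-exo-trig addition of the hydroperoxide to the unmasked ketone. Both new stereocentres (C(4a) at C–C bond formation, C(3) at oxygen capture) arise from planar radicals with no controlling element nearby, so 22 is expected as four diastereomers that are carried on and separated after step 11. The step needs regioselectivity within 20 (secured by the enol ether), chemoselectivity for the unhindered CH2= terminus over the trisubstituted chain alkene (steric preference of the tertiary radical) and over hydrogen abstraction from the benzylic allylic CH2 (peroxyl radicals are intercepted by Mn(OAc)2 and 20 is in excess), and tolerance of the first radical towards dioxygen (delocalised radical, reversible oxygen capture, as for 1,3-dicarbonyl radicals).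

Step 11
Reactants: 22 (2R)-2-[(2R,4R,8E)-2-hydroperoxy-2,4,8-trimethyl-10-phenyldec-8-en-1-yl]-5-methoxy-2-methylfuran-3(2H)-one (diastereomer mixture); 23 water
Product: 25 (3R,4aR,7aR)-3-[(2R,6E)-2,6-dimethyl-8-phenyloct-6-en-1-yl]-7a-hydroxy-3,4a-dimethyltetrahydrofuro[3,2-c][1,2]dioxin-6(3H)-one, via hydroperoxy tetronic acid 24 (not isolated)
Conditions: 1 M aq. HCl/THF (1:5), 0 → 23 °C; silica gel chromatography, then preparative HPLC to separate the four diastereomers
Reagents that add atoms: water, O
Why: Acid hydrolysis of the vinylogous methyl carbonate (protonation at C4 of the furanone, addition of water, loss of methanol) should unmask tetronic acid 24, whose ketone tautomer is captured by the tertiary hydroperoxide in a 6-exo-trig ring–chain closure; the tether can only reach the carbonyl face syn to C(4), so the fusion is cis and (4aR) sets (7aR) under thermodynamic control.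

**Compound list**

1 | (R)-citronellal | O=CC[C@H](C)CCC=C(C)C | starting material
2 | methylmagnesium bromide | C[Mg]Br | starting material
3 | (4R)-4,8-dimethylnon-7-en-2-ol | CC(O)C[C@H](C)CCC=C(C)C | intermediate
4 | ozone | [O-][O+]=O | starting material
5 | (4R)-4-methylheptane-1,6-diol | CC(O)C[C@H](C)CCCO | intermediate
6 | 4-methylbenzenesulfonyl chloride | Cc1ccc(cc1)S(=O)(=O)Cl | starting material
7 | (4R)-6-hydroxy-4-methylheptyl 4-methylbenzenesulfonate | CC(O)C[C@H](C)CCCOS(=O)(=O)c1ccc(C)cc1 | intermediate
8 | lithium acetylide ethylenediamine complex | [Li]C#C.NCCN | starting material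
9 | (4R)-4-methylnon-8-yn-2-ol | CC(O)C[C@H](C)CCCC#C | intermediate
10 | (4R)-4-methylnon-8-yn-2-one | CC(=O)C[C@H](C)CCCC#C | intermediate
11 | methyltriphenylphosphonium bromide | C[P+](c1ccccc1)(c1ccccc1)c1ccccc1.[Br-] | starting material
12 | (4R)-2,4-dimethylnon-1-en-8-yne | C=C(C)C[C@H](C)CCCC#C | intermediate
13 | trimethylaluminium | C[Al](C)C | starting material
14 | benzyl bromide | BrCc1ccccc1 | starting material
15 | dimethyl[(1E,6R)-2,6,8-trimethylnona-1,8-dien-1-yl]alane | C=C(C)C[C@H](C)CCC/C(C)=C/[Al](C)C | intermediate
16 | (4R,8E)-2,4,8-trimethyl-10-phenyldeca-1,8-diene | C=C(C)C[C@H](C)CCC/C(C)=C/Cc1ccccc1 | intermediate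
17 | methyl 3-oxopentanoate | CCC(=O)CC(=O)OC | starting material
18 | bromine | BrBr | starting material
19 | methyl 4-bromo-3-oxopentanoate (racemic) | COC(=O)CC(=O)C(C)Br | intermediate
20 | 5-methoxy-2-methylfuran-3(2H)-one (racemic) | CC1OC(OC)=CC1=O | intermediate
21 | dioxygen | O=O | starting material
22 | (2R)-2-[(2R,4R,8E)-2-hydroperoxy-2,4,8-trimethyl-10-phenyldec-8-en-1-yl]-5-methoxy-2-methylfuran-3(2H)-one (isomer leading to the target; formed with three diastereomers) | C/C(=C\Cc1ccccc1)CCC[C@@H](C)C[C@@](C)(OO)C[C@@]1(C)OC(OC)=CC1=O | intermediate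
23 | water | O | starting material
24 | (5R)-5-[(2R,4R,8E)-2-hydroperoxy-2,4,8-trimethyl-10-phenyldec-8-en-1-yl]-4-hydroxy-5-methylfuran-2(5H)-one | C/C(=C\Cc1ccccc1)CCC[C@@H](C)C[C@@](C)(OO)C[C@@]1(C)OC(=O)C=C1O | intermediate
25 | (3R,4aR,7aR)-3-[(2R,6E)-2,6-dimethyl-8-phenyloct-6-en-1-yl]-7a-hydroxy-3,4a-dimethyltetrahydrofuro[3,2-c][1,2]dioxin-6(3H)-one | C/C(=C\Cc1ccccc1)CCC[C@@H](C)C[C@]1(C)C[C@@]2(C)OC(=O)C[C@@]2(O)OO1 | target

**Step count and risks**

Total step count: 11. Longest linear sequence: 9 steps (steps 1–7, 10, 11, from (R)-citronellal).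

Steps most likely to fail:

Step 10. The furanone radical may be consumed by direct oxygenation or dimerisation faster than it adds to the unactivated alkene, and there is no facial selectivity at C(4a) or C(3) even if the union works. The fallback uses known reaction types, sets out from diene 16 and returns at 24. A carbonyl-ene reaction of 16 with methyl pyruvate under [Cu((R,R)-t-Bu-box)](SbF6)2 (divalent copper; this ligand enantiomer is expected, from the chelate model of pyruvate additions, to give the 2R alcohol) should give methyl (2R,6R,10E)-2-hydroxy-2,6,10-trimethyl-4-methylidene-12-phenyldodec-10-enoate F1. Its trisubstituted double-bond isomer would lead to the same tertiary radical later. Acetylation (Ac2O, DMAP, Et3N) gives methyl (2R,6R,10E)-2-acetoxy-2,6,10-trimethyl-4-methylidene-12-phenyldodec-10-enoate F2. Isayama–Mukaiyama hydroperoxysilylation (Co(acac)2, divalent cobalt, O2, Et3SiH, stopped before the chain alkene reacts) gives methyl (2R,4R,6R,10E)-2-acetoxy-2,4,6,10-tetramethyl-12-phenyl-4-[(triethylsilyl)peroxy]dodec-10-enoate F3 with its C4 epimer. Dieckmann cyclisation (LiHMDS, THF, −78 °C) gives (5R)-4-hydroxy-5-methyl-5-{(2R,4R,8E)-2,4,8-trimethyl-10-phenyl-2-[(triethylsilyl)peroxy]dec-8-en-1-yl}furan-2(5H)-one F4. HF·pyridine then releases 24, which closes to 25. Only the two C(3) epimers then need separating.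

Step 11. The aqueous acid needed to hydrolyse the vinylogous carbonate may also trigger Hock-type cleavage or dehydration at the free tertiary hydroperoxide before the ring closes. The fallback sets out from 22 and returns at 24. The hydroperoxide is first silylated (Et3SiCl, imidazole, DMF) to (2R)-5-methoxy-2-methyl-2-{(2R,4R,8E)-2,4,8-trimethyl-10-phenyl-2-[(triethylsilyl)peroxy]dec-8-en-1-yl}furan-3(2H)-one F5. The enol ether is then hydrolysed under more forcing aqueous acid to the silyl-peroxy tetronic acid F4. Buffered HF·pyridine finally liberates 24, so that hydrolysis and peroxide closure are no longer coupled.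

Step 9. Intermolecular C-alkylation of the β-keto ester enolate, Favorskii-type contraction or loss of HBr may outrun the 5-exo O-alkylation. The fallback sets out from 19 and returns at 20. Heating 19 neat (about 120 °C) closes the lactone with loss of bromomethane to 4-hydroxy-5-methylfuran-2(5H)-one F6. O-methylation with diazomethane (Et2O, 0 °C) then gives both enol ethers: 20, expected as the minor product, is separated by chromatography from the conjugated isomer 4-methoxy-5-methylfuran-2(5H)-one F7.

Further compounds
F1 | step 10 | methyl (2R,6R,10E)-2-hydroxy-2,6,10-trimethyl-4-methylidene-12-phenyldodec-10-enoate | C/C(=C\Cc1ccccc1)CCC[C@@H](C)CC(=C)C[C@@](C)(O)C(=O)OC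
F2 | step 10 | methyl (2R,6R,10E)-2-acetoxy-2,6,10-trimethyl-4-methylidene-12-phenyldodec-10-enoate | C/C(=C\Cc1ccccc1)CCC[C@@H](C)CC(=C)C[C@@](C)(OC(C)=O)C(=O)OC
F3 | step 10 | methyl (2R,4R,6R,10E)-2-acetoxy-2,4,6,10-tetramethyl-12-phenyl-4-[(triethylsilyl)peroxy]dodec-10-enoate | C/C(=C\Cc1ccccc1)CCC[C@@H](C)C[C@@](C)(OO[Si](CC)(CC)CC)C[C@@](C)(OC(C)=O)C(=O)OC
F4 | step 10 | (5R)-4-hydroxy-5-methyl-5-{(2R,4R,8E)-2,4,8-trimethyl-10-phenyl-2-[(triethylsilyl)peroxy]dec-8-en-1-yl}furan-2(5H)-one | C/C(=C\Cc1ccccc1)CCC[C@@H](C)C[C@@](C)(OO[Si](CC)(CC)CC)C[C@@]1(C)OC(=O)C=C1O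
F5 | step 11 | (2R)-5-methoxy-2-methyl-2-{(2R,4R,8E)-2,4,8-trimethyl-10-phenyl-2-[(triethylsilyl)peroxy]dec-8-en-1-yl}furan-3(2H)-one | C/C(=C\Cc1ccccc1)CCC[C@@H](C)C[C@@](C)(OO[Si](CC)(CC)CC)C[C@@]1(C)OC(OC)=CC1=O
F6 | step 9 | 4-hydroxy-5-methylfuran-2(5H)-one | CC1OC(=O)C=C1O
F7 | step 9 | 4-methoxy-5-methylfuran-2(5H)-one | CC1OC(=O)C=C1OC
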